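Mallotojaponin is disconnected at the bond between C5 of ring B (acetophenone numbering: C1 acetyl, C3 the CH2 bridge, C4 the oxygen para to acetyl) and its 3-methylbut-2-enyl group. That group is delivered last from the C4 oxygen by an aromatic Claisen rearrangement, which makes the C5–CH2 bond with allylic inversion and frees the C4 hydroxyl in one operation. C5 is the only hydrogen-bearing ring carbon; the other ortho carbon (C3) and the para carbon (C1) are blocked. The precursor is the prenyl-free bis-acetophenone carrying a 2-methylbut-3-en-2-yl ether on ring B O4, assembled from a ring A Mannich base and a ring B propargyl ether, then semi-hydrogenated.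

Key step: step 7

Remark on the chemistry: an acetyl group flanked by two hydroxyls hydrogen-bonds only one of them at a time, so O-selectivity is taken from acidity (the hydroxyl para to acetyl is a vinylogous acid) and is exercised on the ring B monomer, not on the pentahydroxy dimer; the ring A C-methyl is brought in with commercial 2,4,6-trihydroxytoluene, and phloroacetophenone is used dried (it is sold as the monohydrate).

Step 1
Reactants: 1 2,4,6-trihydroxytoluene
Product: 2 1-(2,4,6-trihydroxy-3-methylphenyl)ethanone
Conditions: AcCl, AlCl3, PhNO2/CH2Cl2, 0 °C to rt; then ice/aq. HCl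
Reagents that add atoms: acetyl chloride, CC(=O)Cl
Why: Friedel–Crafts C-acylation of the strongly activated phloroglucinol nucleus, in which the two unsubstituted ring carbons of 1 are equivalent so that a single ketone can form, and the first acetyl group deactivates the ring against a second acylation.

Step 2
Reactants: 2 1-(2,4,6-trihydroxy-3-methylphenyl)ethanone
Product: 3 1-(2,6-dihydroxy-4-methoxy-3-methylphenyl)ethanone
Conditions: Me2SO4 (1.0 equiv), K2CO3 (1.1 equiv), acetone, rt to 40 °C
Reagents that add atoms: dimethyl sulfate, COS(=O)(=O)OC
Why: Williamson O-methylation under weak base, in which the hydroxyl para to the acetyl group is the most acidic and is not held in the carbonyl hydrogen bond, so one equivalent of base and dimethyl sulfate should methylate it ahead of the two ortho hydroxyls.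

Step 3
Reactants: 3 1-(2,6-dihydroxy-4-methoxy-3-methylphenyl)ethanone
Product: 4 1-{3-[(dimethylamino)methyl]-2,6-dihydroxy-4-methoxy-5-methylphenyl}ethanone
Conditions: CH2=NMe2+ I− (Eschenmoser's salt, 1.05 equiv), K2CO3 (1.1 equiv), MeCN, 0 °C to rt
Reagents that add atoms: N,N-dimethylmethyleneiminium iodide, C=[N+](C)C.[I-]
Why: Phenolic Mannich aminomethylation with a preformed iminium salt, in which 3 offers a single unsubstituted ring carbon (between OMe and OH) so substitution can occur only there, and the low temperature keeps the ortho-hydroxybenzylamine from eliminating.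

Step 4
Reactants: 5 1-(2,4,6-trihydroxyphenyl)ethanone (phloroacetophenone); 6 2-methylbut-3-yn-2-ol
Product: 8 1-[2,6-dihydroxy-4-(2-methylbut-3-yn-2-yloxy)phenyl]ethanone, via 2-methylbut-3-yn-2-yl trifluoroacetate 7 (not isolated)
Conditions: 6, (CF3CO)2O, DBU, MeCN, −5 °C; then added to 5, DBU (1.1 equiv), CuCl2·2H2O (1 mol %), MeCN, −5 to 0 °C
Reagents that add atoms: trifluoroacetic anhydride, O=C(OC(=O)C(F)(F)F)C(F)(F)F (its trifluoroacetyl group is held only in intermediate 7)
Why: Copper-catalysed propargylic etherification of a phenoxide with a tertiary propargylic ester, in which one equivalent of DBU ionises only the hydroxyl para to the acetyl group so the tertiary ether should form there, and the cold conditions leave the aryl propargyl ether intact.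

Step 5
Reactants: 4 1-{3-[(dimethylamino)methyl]-2,6-dihydroxy-4-methoxy-5-methylphenyl}ethanone; 8 1-[2,6-dihydroxy-4-(2-methylbut-3-yn-2-yloxy)phenyl]ethanone
Product: 10 1-[3-(3-acetyl-2,4-dihydroxy-6-methoxy-5-methylbenzyl)-2,6-dihydroxy-4-(2-methylbut-3-yn-2-yloxy)phenyl]ethanone, via ring A ortho-quinone methide 9 (not isolated)
Conditions: 8 (3 equiv), dioxane, 90 °C, slow addition of 4, N2 sweep
Reagents that add atoms: none
Why: Thermal elimination of dimethylamine from the ortho-hydroxybenzylamine gives ortho-quinone methide 9, which is captured in a conjugate (Friedel–Crafts-type) addition by one of the two equivalent free ring carbons of 8 and re-aromatises; ring A has no free carbon and can only be the electrophile, excess 8 and slow addition should hold back double benzylation and self-condensation, and 90 °C stays below the cyclisation temperature of the propargyl ether.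

Step 6
Reactants: 10 1-[3-(3-acetyl-2,4-dihydroxy-6-methoxy-5-methylbenzyl)-2,6-dihydroxy-4-(2-methylbut-3-yn-2-yloxy)phenyl]ethanone
Product: 11 1-[3-(3-acetyl-2,4-dihydroxy-6-methoxy-5-methylbenzyl)-2,6-dihydroxy-4-(2-methylbut-3-en-2-yloxy)phenyl]ethanone
Conditions: H2 (1 atm), Pd/CaCO3 poisoned with Pb(OAc)2, quinoline, EtOAc, rt
Reagents that add atoms: none
Why: Lindlar semi-hydrogenation, in which the lead- and quinoline-poisoned palladium surface reduces the terminal alkyne to the vinyl group and should stop there, leaving the aryl ketones, the arenes and the tertiary C–O bond untouched when hydrogen uptake is halted after one equivalent.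

Step 7
Reactants: 11 1-[3-(3-acetyl-2,4-dihydroxy-6-methoxy-5-methylbenzyl)-2,6-dihydroxy-4-(2-methylbut-3-en-2-yloxy)phenyl]ethanone
Product: 13 mallotojaponin, via ring B cyclohexa-2,4-dienone 12 (not isolated)
Conditions: PhMe (degassed), 110 °C, sealed tube
Reagents that add atoms: none
Why: A concerted [3,3] sigmatropic shift (aromatic Claisen rearrangement) through a chair-like six-membered transition state breaks the O–C(CH3)2 bond at ring B O4 while the vinyl CH2 terminus bonds to ring B C5, giving cyclohexadienone 12, which enolises to the phenol 13. The closest known reaction type is the thermal ortho-Claisen rearrangement of aryl 1,1-dimethylallyl ethers of hydroxyacetophenones to ortho-prenylphenols. No ring is closed, and the sp3 carbon created in 12 (racemic) is flattened again on enolisation, so no stereochemistry has to be controlled, while the allylic inversion fixes the linear 3-methylbut-2-enyl connectivity. The selectivity needed is C5 over the other ortho carbon C3 and the para carbon C1: C3 bears the CH2 bridge and C1 the acetyl group, so shifts to them give dienones that cannot enolise and can only return, whereas the C5 product is drained off irreversibly. The gem-dimethyl group and the electron-rich ring should allow the shift in neutral toluene near 110 °C, which avoids acid-induced ionisation of the tertiary ether, chroman formation from the product and base-induced scission of the methylene bridge.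

Compound list
1 | 2,4,6-trihydroxytoluene (2-methylbenzene-1,3,5-triol) | Cc1c(O)cc(O)cc1O | starting material
2 | 1-(2,4,6-trihydroxy-3-methylphenyl)ethanone | CC(=O)c1c(O)cc(O)c(C)c1O | intermediate
3 | 1-(2,6-dihydroxy-4-methoxy-3-methylphenyl)ethanone | CC(=O)c1c(O)cc(OC)c(C)c1O | intermediate
4 | 1-{3-[(dimethylamino)methyl]-2,6-dihydroxy-4-methoxy-5-methylphenyl}ethanone | CC(=O)c1c(O)c(CN(C)C)c(OC)c(C)c1O | intermediate
5 | 1-(2,4,6-trihydroxyphenyl)ethanone (phloroacetophenone) | CC(=O)c1c(O)cc(O)cc1O | starting material
6 | 2-methylbut-3-yn-2-ol | CC(C)(O)C#C | starting material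
7 | 2-methylbut-3-yn-2-yl trifluoroacetate | CC(C)(OC(=O)C(F)(F)F)C#C | intermediate (not isolated)
8 | 1-[2,6-dihydroxy-4-(2-methylbut-3-yn-2-yloxy)phenyl]ethanone | CC(=O)c1c(O)cc(OC(C)(C)C#C)cc1O | intermediate
9 | 2-acetyl-3-hydroxy-5-methoxy-4-methyl-6-methylidenecyclohexa-2,4-dien-1-one (ring A ortho-quinone methide) | C=C1C(=O)C(C(C)=O)=C(O)C(C)=C1OC | intermediate (not isolated)
10 | 1-[3-(3-acetyl-2,4-dihydroxy-6-methoxy-5-methylbenzyl)-2,6-dihydroxy-4-(2-methylbut-3-yn-2-yloxy)phenyl]ethanone | COc1c(C)c(O)c(C(C)=O)c(O)c1Cc1c(OC(C)(C)C#C)cc(O)c(C(C)=O)c1O | intermediate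
11 | 1-[3-(3-acetyl-2,4-dihydroxy-6-methoxy-5-methylbenzyl)-2,6-dihydroxy-4-(2-methylbut-3-en-2-yloxy)phenyl]ethanone | COc1c(C)c(O)c(C(C)=O)c(O)c1Cc1c(OC(C)(C)C=C)cc(O)c(C(C)=O)c1O | intermediate
12 | 4-acetyl-2-[(3-acetyl-2,4-dihydroxy-6-methoxy-5-methylphenyl)methyl]-3,5-dihydroxy-6-(3-methylbut-2-en-1-yl)cyclohexa-2,4-dien-1-one (racemic) | COc1c(C)c(O)c(C(C)=O)c(O)c1CC1=C(O)C(C(C)=O)=C(O)C(CC=C(C)C)C1=O | intermediate (not isolated)
13 | mallotojaponin, 1-[3-(3-acetyl-2,4-dihydroxy-6-methoxy-5-methylbenzyl)-2,4,6-trihydroxy-5-(3-methylbut-2-en-1-yl)phenyl]ethanone | COc1c(C)c(O)c(C(C)=O)c(O)c1Cc1c(O)c(CC=C(C)C)c(O)c(C(C)=O)c1O | target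

Total step count: 7. Longest linear sequence: 6 steps (steps 1, 2, 3, 5, 6, 7).

Steps most likely to fail

Step 7. Heterolysis of the tertiary allyl ether (loss of the allyl group as isoprene) may outrun the sigmatropic shift. Prolonged heating may also open the methylene bridge by retro-conjugate addition and scramble the two rings, and traces of acid may close the new prenyl group onto a neighbouring hydroxyl. The fallback moves the rearrangement ahead of bridge formation. It sets out from 8 and 4 and comes back at 13.
- Compound 8 is semi-hydrogenated (H2, Pd/CaCO3 poisoned with Pb(OAc)2, quinoline, EtOAc) to 1-[2,6-dihydroxy-4-(2-methylbut-3-en-2-yloxy)phenyl]ethanone F1.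
- Heating F1 in toluene should give, by the same [3,3] shift to one of its two equivalent ortho carbons, 1-[2,4,6-trihydroxy-3-(3-methylbut-2-en-1-yl)phenyl]ethanone F2, which has no bridge to scramble and a single free ring carbon.
- F2 is then heated with Mannich base 4 in dioxane at 90 °C (via 9), which should give 13 directly.

Step 5. The quinone methide may attack a second molecule of the Mannich base at its substituted carbon (self-condensation), the product may be benzylated a second time at the remaining ring B carbon, and the propargyl ether may begin to cyclise thermally. The fallback generates the electrophile at ambient temperature. It sets out from 4 and 8 and comes back at 10.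
- Compound 4 is quaternised with MeI in acetone at rt to (3-acetyl-2,4-dihydroxy-6-methoxy-5-methylphenyl)methyl-trimethylammonium iodide F3.
- F3 is stirred with excess 8 and K2CO3 in MeCN at 0 °C to rt, where loss of trimethylamine releases 9 without heating and its capture by 8 should give 10.

Step 4. Over-alkylation at a second hydroxyl, competing C-alkylation at the two free ring carbons of the small symmetric triol, or copper-promoted cyclisation of the ether may erode the mono-ether. The fallback postpones etherification until after the bridge is in place. It sets out from 4 and 5 and comes back at 10.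
- Compound 4 is heated with excess 5 in dioxane at 90 °C (via 9) to 1-[3-(3-acetyl-2,4-dihydroxy-6-methoxy-5-methylbenzyl)-2,4,6-trihydroxyphenyl]ethanone F4, a robust coupling with no sensitive ether present.
- F4, which has only one free ring B carbon and whose ring B hydroxyl para to acetyl remains the most acidic site, is alkylated with 7 (made from 6 as in step 4; CuCl2·2H2O, one equivalent of DBU, MeCN, 0 °C) to rejoin the route at 10.

Further compounds
F1 | step 7 | 1-[2,6-dihydroxy-4-(2-methylbut-3-en-2-yloxy)phenyl]ethanone | CC(=O)c1c(O)cc(OC(C)(C)C=C)cc1O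
F2 | step 7 | 1-[2,4,6-trihydroxy-3-(3-methylbut-2-en-1-yl)phenyl]ethanone | CC(=O)c1c(O)cc(O)c(CC=C(C)C)c1O
F3 | step 5 | (3-acetyl-2,4-dihydroxy-6-methoxy-5-methylphenyl)methyl-trimethylammonium iodide | CC(=O)c1c(O)c(C[N+](C)(C)C)c(OC)c(C)c1O.[I-]
F4 | step 4 | 1-[3-(3-acetyl-2,4-dihydroxy-6-methoxy-5-methylbenzyl)-2,4,6-trihydroxyphenyl]ethanone | COc1c(C)c(O)c(C(C)=O)c(O)c1Cc1c(O)cc(O)c(C(C)=O)c1O
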